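**Plan**

- Lignan numbering: C7 is the oxolane carbon carrying ring A, C8 carries C9H2OH, C8' carries the C7'H2 benzyl of ring B, and C9' is the ring OCH2. The retrosynthesis first cuts the C7–O bond, which uncovers the C2-symmetric (8R,8'R) tetraol 12. It then cuts the central C8–C8' bond, which halves 12 into two identical 3-arylpropanoyl units.
- The last step is possible because ring A is a free 4-alkyl-2,6-dimethoxyphenol whose benzylic C7–H lies para to the OH. Two-electron oxidation therefore gives a para-quinone methide at C7, and O9' sits four atoms away, right for a five-membered closure.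
- Forward: sinapic acid is saturated and O-benzylated, then attached to the oxazolidinone. Oxidative enolate homocoupling joins the chain at C8–C8'. The auxiliary is removed by reduction, the phenols are unmasked, and the only ring (the oxolane) closes last at the anode.
- Stereochemistry: C8 and C8' come from the (S)-4-benzyl-oxazolidinone in the homocoupling. C7 is set by C8 during ring closure (aryl trans to C9), supported by reversibility of the para-hydroxybenzyl ether.
- The two syringyl units of 12 are homotopic, so the single closure is a desymmetrization. It is held at one ring by the charge passed, with recovery of 12.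

Key step: step 7

Remark: name and SMILES of the target agree (7S,8R,8'R). On the oxolane this places the C7 aryl trans to the C8 hydroxymethyl and the hydroxymethyl cis to the C8' benzyl, as the (R,R) backbone of 12 requires.

**Route**

Step 1
Reactants: 1 sinapic acid
Product: 2 3-(4-hydroxy-3,5-dimethoxyphenyl)propanoic acid
Conditions: H2 (1 atm), 10% Pd/C, MeOH, rt
Reagents that add atoms: none
Why: Catalytic hydrogenation over Pd/C should saturate the conjugated cinnamic double bond chemoselectively, leaving arene, phenol and acid untouched.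

Step 2
Reactants: 2 3-(4-hydroxy-3,5-dimethoxyphenyl)propanoic acid; 3 benzyl bromide
Product: 5 3-(4-benzyloxy-3,5-dimethoxyphenyl)propanoic acid, via benzyl ester 4 (not isolated)
Conditions: BnBr, K2CO3, DMF, 60 °C; then 2 M NaOH, MeOH, 60 °C; HCl work-up
Reagents that add atoms: benzyl bromide 3, BrCc1ccccc1; sodium hydroxide, [Na+].[OH-]
Why: Williamson O-alkylation under carbonate should benzylate both the hindered phenoxide and the carboxylate, and saponification in the same flask cleaves only the benzyl ester, leaving the aryl benzyl ether that later withstands amide base, CuCl2 and hydride.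

Step 3
Reactants: 5 3-(4-benzyloxy-3,5-dimethoxyphenyl)propanoic acid; 6 (S)-4-benzyl-2-oxazolidinone
Product: 8 (S)-4-benzyl-3-[3-(4-benzyloxy-3,5-dimethoxyphenyl)propanoyl]oxazolidin-2-one, via mixed pivalic anhydride 7 (not isolated)
Conditions: PivCl, Et3N, THF, −20 °C; then LiCl, 6, −20 °C → rt
Reagents that add atoms: (S)-4-benzyl-2-oxazolidinone 6, O=C1N[C@@H](Cc2ccccc2)CO1
Why: N-Acylation of the oxazolidinone through the mixed pivalic anhydride with LiCl activation is the standard mild way to attach this auxiliary, the hindered pivaloyl carbonyl steering attack to the arylpropanoyl group.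

Step 4
Reactants: 8 (S)-4-benzyl-3-[3-(4-benzyloxy-3,5-dimethoxyphenyl)propanoyl]oxazolidin-2-one (two molecules)
Product: 10 (2R,3R)-2,3-bis(4-benzyloxy-3,5-dimethoxybenzyl)-1,4-bis[(S)-4-benzyl-2-oxooxazolidin-3-yl]butane-1,4-dione, via lithium Z-enolate 9 (not isolated)
Conditions: LiN(iPr)2, THF, −78 °C; then CuCl2, DMF, −78 → 0 °C
Reagents that add atoms: none
Why: Oxidative enolate homocoupling with divalent copper (CuCl2) should form the C8–C8' bond, each chelated Z-enolate reacting on the face away from the 4-benzyl group of the (S)-auxiliary so that both new stereocentres come out R, with any minor diastereomer removed by chromatography or crystallization.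

Step 5
Reactants: 10 (2R,3R)-bis(acyl oxazolidinone) dimer
Product: 11 (2R,3R)-2,3-bis(4-benzyloxy-3,5-dimethoxybenzyl)butane-1,4-diol
Conditions: LiBH4, MeOH (stoichiometric), THF, 0 °C → rt
Reagents that add atoms: none
Why: Reductive cleavage of N-acyl oxazolidinones with LiBH4 should deliver both primary alcohols without touching the α-stereocentres or the benzyl ethers, and any lactone formed by internal acyl transfer is reduced onward to the same diol.

Step 6
Reactants: 11 (2R,3R)-2,3-bis(4-benzyloxy-3,5-dimethoxybenzyl)butane-1,4-diol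
Product: 12 (8R,8'R)-5,5'-dimethoxysecoisolariciresinol
Conditions: H2 (1 atm), 10% Pd/C, EtOAc/MeOH, rt
Reagents that add atoms: none
Why: Hydrogenolysis of aryl benzyl ethers over Pd/C should be clean because 11 holds no other reducible group and no benzylic C–O bond, so both syringyl phenols are unmasked without change at C8 and C8'.

Step 7
Reactants: 12 (8R,8'R)-5,5'-dimethoxysecoisolariciresinol
Product: 14 (+)-(7S,8R,8'R)-5,5'-dimethoxylariciresinol, via quinone methide 13 (not isolated)
Conditions: graphite anode, Pt cathode, undivided cell, controlled potential at the first phenol wave (set by cyclic voltammetry), about 1 F per mol, Bu4NBF4 (0.1 M), 2,6-lutidine (2 equiv), MeCN, 0 °C; then rt, 1 h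
Reagents that add atoms: none
Why: At the lutidine-assisted first wave one syringyl phenol of 12 is oxidised to its phenoxyl radical, and net loss of two electrons, the phenolic proton and one C7 proton (phenoxyl disproportionation, or a second electron transfer followed by deprotonation) gives the para-quinone methide 13, while the cathode turns the released protons into H2. The closest known reaction types are the oxidation of 4-alkyl-2,6-dimethoxyphenols to para-quinone methides with Ag2O or DDQ followed by 1,6-addition of an alcohol, and the anodic benzylic alkoxylation of 4-alkylphenols. The oxolane closes by 5-exo-trig attack of the C9' hydroxyl on the exocyclic C7 of 13, which restores the aromatic ring A; the C9 hydroxyl could only close a four-membered ring. The new C7 stereocentre is governed by C8, the aryl group taking the face trans to the C9 hydroxymethyl (7S), and since the para-hydroxybenzyl ether can reopen to 13 in the buffered medium the trans isomer should also be the thermodynamic sink. Because the two halves of 12 are homotopic, oxidation at either ring leads to the same compound, and mono- over double cyclization is secured only by the charge (about half of what full conversion needs), with unchanged 12 recovered and recycled. Benzylic C7–H functionalization should win over spiro-etherification at C1 by the C9 hydroxyl because the low potential and the base keep the chemistry at the phenoxyl and quinone methide level, away from a free phenoxonium ion.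

**Compound list**

1 | sinapic acid | COc1cc(/C=C/C(=O)O)cc(OC)c1O | starting material
2 | 3-(4-hydroxy-3,5-dimethoxyphenyl)propanoic acid | COc1cc(CCC(=O)O)cc(OC)c1O | intermediate
3 | benzyl bromide | BrCc1ccccc1 | starting material
4 | benzyl 3-(4-benzyloxy-3,5-dimethoxyphenyl)propanoate | COc1cc(CCC(=O)OCc2ccccc2)cc(OC)c1OCc1ccccc1 | intermediate (not isolated)
5 | 3-(4-benzyloxy-3,5-dimethoxyphenyl)propanoic acid | COc1cc(CCC(=O)O)cc(OC)c1OCc1ccccc1 | intermediate
6 | (S)-4-benzyl-2-oxazolidinone | O=C1N[C@@H](Cc2ccccc2)CO1 | starting material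
7 | 3-(4-benzyloxy-3,5-dimethoxyphenyl)propanoic pivalic anhydride | COc1cc(CCC(=O)OC(=O)C(C)(C)C)cc(OC)c1OCc1ccccc1 | intermediate (not isolated)
8 | (S)-4-benzyl-3-[3-(4-benzyloxy-3,5-dimethoxyphenyl)propanoyl]oxazolidin-2-one | COc1cc(CCC(=O)N2[C@@H](Cc3ccccc3)COC2=O)cc(OC)c1OCc1ccccc1 | intermediate
9 | lithium Z-enolate of 8 | COc1cc(C/C=C(\O[Li])N2[C@@H](Cc3ccccc3)COC2=O)cc(OC)c1OCc1ccccc1 | intermediate (not isolated)
10 | (2R,3R)-2,3-bis(4-benzyloxy-3,5-dimethoxybenzyl)-1,4-bis[(S)-4-benzyl-2-oxooxazolidin-3-yl]butane-1,4-dione | COc1cc(C[C@@H](C(=O)N2[C@@H](Cc3ccccc3)COC2=O)[C@@H](Cc2cc(OC)c(OCc3ccccc3)c(OC)c2)C(=O)N2[C@@H](Cc3ccccc3)COC2=O)cc(OC)c1OCc1ccccc1 | intermediate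
11 | (2R,3R)-2,3-bis(4-benzyloxy-3,5-dimethoxybenzyl)butane-1,4-diol | COc1cc(C[C@@H](CO)[C@@H](Cc2cc(OC)c(OCc3ccccc3)c(OC)c2)CO)cc(OC)c1OCc1ccccc1 | intermediate
12 | (8R,8'R)-5,5'-dimethoxysecoisolariciresinol, (2R,3R)-2,3-bis(4-hydroxy-3,5-dimethoxybenzyl)butane-1,4-diol | COc1cc(C[C@@H](CO)[C@@H](Cc2cc(OC)c(O)c(OC)c2)CO)cc(OC)c1O | intermediate
13 | C7 para-quinone methide of 12 (ring A as 2,6-dimethoxy-4-alkylidenecyclohexa-2,5-dienone, 8R,8'R) | COC1=CC(=C[C@@H](CO)[C@@H](Cc2cc(OC)c(O)c(OC)c2)CO)C=C(OC)C1=O | intermediate (not isolated)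
14 | (+)-(7S,8R,8'R)-5,5'-dimethoxylariciresinol, 4-[(2S,3R,4R)-4-(4-hydroxy-3,5-dimethoxybenzyl)-3-(hydroxymethyl)oxolan-2-yl]-2,6-dimethoxyphenol | COc1cc(C[C@H]2CO[C@H](c3cc(OC)c(O)c(OC)c3)[C@H]2CO)cc(OC)c1O | target

**Totals**

Total step count: 7. Longest linear sequence: 7 steps (from sinapic acid).

**Steps most likely to fail**

Step 7. The oxidation may not stop after one ring: the product still carries one oxidizable syringyl unit, so a second two-electron oxidation with closure of a second ring can compete. The cyclized phenol can also be oxidized again at C7. At too high a potential the C9 hydroxyl may attack the ring carbon C1 instead, and the electrode may foul.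

Fallback, from 12 back to 14: the two rings are told apart by a protecting group and a chemical one-electron oxidant is used. Phenol-selective alkylation of 12 with one equivalent of benzyl bromide 3 (K2CO3, acetone) should give the ring-B mono-benzyl ether F1. Recovered 12 is reused, and doubly benzylated material is 11 and re-enters at step 6. Ag2O in CH2Cl2 should oxidise the single free syringyl phenol to the quinone methide F2 (not isolated), and the C9' hydroxyl closes the oxolane, helped if needed by a trace of acid. This gives the ring-B benzyl ether of the target F3, with the aryl trans to C9 as in the main route. Brief hydrogenolysis (H2, Pd/C, EtOAc, stopped after one equivalent) removes the aryl benzyl ether and gives 14.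

Step 4. The homocoupling may give low conversion or poor diastereocontrol, for example through competing α-chlorination or proton return to the enolate, or through partial mismatch in the radical recombination.

Fallback, from 8 back to 11: the C8–C8' bond is built stepwise by two alkylations.
- The sodium Z-enolate F4 of 8 (NaN(SiMe3)2, THF, −78 °C) is alkylated with tert-butyl bromoacetate on the face away from the auxiliary benzyl group, giving tert-butyl (R)-3-(4-benzyloxy-3,5-dimethoxybenzyl)-4-[(S)-4-benzyl-2-oxooxazolidin-3-yl]-4-oxobutanoate F5.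
- LiBH4 (THF, MeOH) reduces the imide selectively to tert-butyl (R)-3-(4-benzyloxy-3,5-dimethoxybenzyl)-4-hydroxybutanoate F6.
- Catalytic TsOH in toluene closes F6 to (R)-4-(4-benzyloxy-3,5-dimethoxybenzyl)dihydrofuran-2(3H)-one F7.
- In parallel, commercial 4-benzyloxy-3,5-dimethoxybenzaldehyde (COc1cc(C=O)cc(OC)c1OCc1ccccc1) is reduced with NaBH4 to (4-benzyloxy-3,5-dimethoxyphenyl)methanol F8 and converted with PBr3 into 4-benzyloxy-3,5-dimethoxybenzyl bromide F9.
- The lithium enolate F10 of F7 (LiN(SiMe3)2, THF, −78 °C) is alkylated with F9 trans to the existing substituent, giving (3R,4R)-3,4-bis(4-benzyloxy-3,5-dimethoxybenzyl)dihydrofuran-2(3H)-one F11.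
- LiAlH4 (THF, 0 °C) reduces F11 to 11.

Step 5. The reduction of the two hindered imides may stall at a hydroxy imide or lactone, or hydride may open the oxazolidinone ring instead of releasing it.

Fallback, from 10 back to 11: the auxiliary is removed by hydrolysis before reduction. LiOH/H2O2 (THF/H2O, 0 °C, Na2SO3 quench) should cleave both imides at the exocyclic carbonyl to give (2R,3R)-2,3-bis(4-benzyloxy-3,5-dimethoxybenzyl)butanedioic acid F12, with recovery of the auxiliary. BH3·THF (0 °C → rt) then reduces the diacid to 11.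

**Further compounds**

F1 | step 7 | (2R,3R)-2-(4-benzyloxy-3,5-dimethoxybenzyl)-3-(4-hydroxy-3,5-dimethoxybenzyl)butane-1,4-diol | COc1cc(C[C@@H](CO)[C@@H](Cc2cc(OC)c(OCc3ccccc3)c(OC)c2)CO)cc(OC)c1O
F2 | step 7 | C7 para-quinone methide of F1 (not isolated) | COC1=CC(=C[C@@H](CO)[C@@H](Cc2cc(OC)c(OCc3ccccc3)c(OC)c2)CO)C=C(OC)C1=O
F3 | step 7 | 4-[(2S,3R,4R)-4-(4-benzyloxy-3,5-dimethoxybenzyl)-3-(hydroxymethyl)oxolan-2-yl]-2,6-dimethoxyphenol | COc1cc(C[C@H]2CO[C@H](c3cc(OC)c(O)c(OC)c3)[C@H]2CO)cc(OC)c1OCc1ccccc1
F4 | step 4 | sodium Z-enolate of 8 (not isolated) | COc1cc(C/C=C(\O[Na])N2[C@@H](Cc3ccccc3)COC2=O)cc(OC)c1OCc1ccccc1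
F5 | step 4 | tert-butyl (R)-3-(4-benzyloxy-3,5-dimethoxybenzyl)-4-[(S)-4-benzyl-2-oxooxazolidin-3-yl]-4-oxobutanoate | COc1cc(C[C@H](CC(=O)OC(C)(C)C)C(=O)N2[C@@H](Cc3ccccc3)COC2=O)cc(OC)c1OCc1ccccc1
F6 | step 4 | tert-butyl (R)-3-(4-benzyloxy-3,5-dimethoxybenzyl)-4-hydroxybutanoate | COc1cc(C[C@H](CC(=O)OC(C)(C)C)CO)cc(OC)c1OCc1ccccc1
F7 | step 4 | (R)-4-(4-benzyloxy-3,5-dimethoxybenzyl)dihydrofuran-2(3H)-one | COc1cc(C[C@H]2COC(=O)C2)cc(OC)c1OCc1ccccc1
F8 | step 4 | (4-benzyloxy-3,5-dimethoxyphenyl)methanol | COc1cc(CO)cc(OC)c1OCc1ccccc1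
F9 | step 4 | 4-benzyloxy-3,5-dimethoxybenzyl bromide | COc1cc(CBr)cc(OC)c1OCc1ccccc1
F10 | step 4 | lithium enolate of F7 (not isolated) | COc1cc(C[C@H]2COC(O[Li])=C2)cc(OC)c1OCc1ccccc1
F11 | step 4 | (3R,4R)-3,4-bis(4-benzyloxy-3,5-dimethoxybenzyl)dihydrofuran-2(3H)-one | COc1cc(C[C@H]2COC(=O)[C@@H]2Cc2cc(OC)c(OCc3ccccc3)c(OC)c2)cc(OC)c1OCc1ccccc1
F12 | step 5 | (2R,3R)-2,3-bis(4-benzyloxy-3,5-dimethoxybenzyl)butanedioic acid | COc1cc(C[C@@H](C(=O)O)[C@@H](Cc2cc(OC)c(OCc3ccccc3)c(OC)c2)C(=O)O)cc(OC)c1OCc1ccccc1
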